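**Retrosynthetic overview**

1. The target is a 14-membered macrolactone (ring atoms O1, C2 lactone C=O, C3 CHMe, C4 ketone, C5 C(OH)CH2OH, C6, C7 =CMe, C8 =CH, C9 CHMe, C10, C11 C=CH2, C12 =CH, C13 =CMe, C14 CHEt). Endgame: C5 diol from its acetonide, C4 ketone from a silyl-protected alcohol, C11=CH2 from a C11 ketone.
2. Key disconnection C8–C9 together with C7–CH3: nickel-catalysed methylative alkyne–enone macrocyclisation of an acyclic ester. The enabling feature is the unit C7(Me)=C8H–C9H(Me)–C10H2–C11: with C11 as a ketone, C9 is the β-carbon of an (E)-crotyl enone, and C7(Me)=C8H is the syn methyl/carbon adduct of a terminal alkyne C7≡C8H.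
3. The ynenone comes from the ester of acid 14 (C2–C8) with iodo alcohol 19 (C12–C14), followed by Nozaki–Hiyama–Kishi coupling with crotonaldehyde (C9–C11 and the C9 methyl) and oxidation.
4. Acid 14: Evans syn aldol (C3, C4) onto the α-quaternary aldehyde 7, whose C5 centre comes from a Sharpless epoxidation and acetylide opening. Alcohol 19: carboalumination–iodination of propargyl alcohol, then catalytic asymmetric ethylation.
5. Ring order: dioxolane (temporary, step 4), then the 14-membered ring (step 16), then dioxolane removed (step 20).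

Key step: step 16

Remark 1: salts of a product that are only protonated on work-up (alkoxides, carboxylates) are not numbered; reactive intermediates that are consumed by a further reagent or that are the primary product of the key step are.
Remark 2: the sense of induction of the nickel–phosphoramidite catalyst in step 16 cannot be predicted with certainty; the route is written for the ligand antipode that delivers (9S).

**Route**

Step 1
Reactants: 1 2-methylidenepropane-1,3-diol
Product: 2 2-{[(4-methoxyphenyl)methoxy]methyl}prop-2-en-1-ol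
Conditions: NaH (1.0 equiv), THF/DMF, 0 °C; PMBCl (1.0 equiv), Bu4NI (cat.), 0 °C → rt
Reagents that add atoms: 4-methoxybenzyl chloride, COc1ccc(CCl)cc1
Why: Williamson etherification of the monosodium alkoxide of a symmetrical diol should give mainly the separable monoether; no stereocentre is involved.

Step 2
Reactants: 2 2-{[(4-methoxyphenyl)methoxy]methyl}prop-2-en-1-ol
Product: 3 [(2S)-2-{[(4-methoxyphenyl)methoxy]methyl}oxiran-2-yl]methanol
Conditions: Ti(OiPr)4 (10 mol %), L-(+)-diethyl tartrate (12 mol %), t-BuOOH (2 equiv, decane), 4 Å MS, CH2Cl2, −20 °C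
Reagents that add atoms: tert-butyl hydroperoxide, CC(C)(C)OO
Why: Sharpless asymmetric epoxidation of a 2-substituted allylic alcohol; L-(+)-tartrate should deliver oxygen to the same face that gives (S)-2-methylglycidol from methallyl alcohol, which sets the future C5 quaternary centre.

Step 3
Reactants: 3 [(2S)-2-{[(4-methoxyphenyl)methoxy]methyl}oxiran-2-yl]methanol
Product: 4 (2R)-2-{[(4-methoxyphenyl)methoxy]methyl}pent-4-yne-1,2-diol
Conditions: LiC≡CH·H2NCH2CH2NH2 (4 equiv), DMSO, rt; aq. NH4Cl
Reagents that add atoms: lithium acetylide (ethylenediamine complex), [Li]C#C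
Why: SN2 opening of the terminal 2,2-disubstituted epoxide at its CH2 by acetylide leaves the C–O bond at the quaternary carbon intact, and a Payne rearrangement of the alkoxide is degenerate here (it leads to the same enantiomer of 4).

Step 4
Reactants: 4 (2R)-2-{[(4-methoxyphenyl)methoxy]methyl}pent-4-yne-1,2-diol
Product: 5 (4S)-4-{[(4-methoxyphenyl)methoxy]methyl}-2,2-dimethyl-4-(prop-2-yn-1-yl)-1,3-dioxolane
Conditions: 2,2-dimethoxypropane, PPTS (cat.), CH2Cl2, rt
Reagents that add atoms: 2,2-dimethoxypropane, COC(C)(C)OC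
Why: acid-catalysed transketalisation closes the five-membered acetonide on the tertiary/primary 1,2-diol without touching the stereocentre.

Step 5
Reactants: 5 (4S)-4-{[(4-methoxyphenyl)methoxy]methyl}-2,2-dimethyl-4-(prop-2-yn-1-yl)-1,3-dioxolane
Product: 6 [(4S)-2,2-dimethyl-4-(prop-2-yn-1-yl)-1,3-dioxolan-4-yl]methanol
Conditions: DDQ, CH2Cl2/pH 7 buffer (10:1), 0 °C → rt
Reagents that add atoms: none
Why: oxidative cleavage of the 4-methoxybenzyl ether by DDQ (benzylic hydride abstraction, hydrolysis of the oxocarbenium ion) should spare the acetonide and the alkyne.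

Step 6
Reactants: 6 [(4S)-2,2-dimethyl-4-(prop-2-yn-1-yl)-1,3-dioxolan-4-yl]methanol
Product: 7 (4R)-2,2-dimethyl-4-(prop-2-yn-1-yl)-1,3-dioxolane-4-carbaldehyde
Conditions: DMP, NaHCO3, CH2Cl2, rt
Reagents that add atoms: none
Why: Dess–Martin oxidation of the primary alcohol; the aldehyde has no α-hydrogen, so the quaternary centre cannot epimerise.

Step 7
Reactants: 7 (4R)-2,2-dimethyl-4-(prop-2-yn-1-yl)-1,3-dioxolane-4-carbaldehyde; 8 (4R)-4-benzyl-3-propanoyl-1,3-oxazolidin-2-one
Product: 11 (4R)-4-benzyl-3-{(2R,3R)-3-[(4R)-2,2-dimethyl-4-(prop-2-yn-1-yl)-1,3-dioxolan-4-yl]-3-hydroxy-2-methylpropanoyl}-1,3-oxazolidin-2-one, via dibutylboron Z-enolate 9 (not isolated), via dibutylboron aldolate 10 (not isolated)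
Conditions: 8, Bu2BOTf, i-Pr2NEt, CH2Cl2, −78 → 0 °C; 7, −78 → 0 °C; pH 7 buffer, MeOH, 30 % H2O2, 0 °C
Reagents that add atoms: none
Why: Evans syn aldol; the Z-boron enolate reacts through a Zimmerman–Traxler chair on the face opposite the auxiliary benzyl group, so the (R)-auxiliary should set the C3 methyl centre (R) and the syn C4 carbinol (R) under reagent control over the α-quaternary aldehyde.

Step 8
Reactants: 11 aldol adduct (named in step 7)
Product: 12 (4R)-4-benzyl-3-{(2R,3R)-3-[(4R)-2,2-dimethyl-4-(prop-2-yn-1-yl)-1,3-dioxolan-4-yl]-2-methyl-3-[(triethylsilyl)oxy]propanoyl}-1,3-oxazolidin-2-one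
Conditions: TESOTf, 2,6-lutidine, CH2Cl2, −78 → 0 °C
Reagents that add atoms: triethylsilyl trifluoromethanesulfonate, CC[Si](CC)(CC)OS(=O)(=O)C(F)(F)F
Why: silylation of the hindered secondary alcohol with the silyl triflate and a non-nucleophilic base, which blocks retro-aldol and later differentiates C4–OH from the diol.

Step 9
Reactants: 12 silyl ether imide (named in step 8)
Product: 14 (2R,3R)-3-[(4R)-2,2-dimethyl-4-(prop-2-yn-1-yl)-1,3-dioxolan-4-yl]-2-methyl-3-[(triethylsilyl)oxy]propanoic acid, via peroxy acid 13 (not isolated)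
Conditions: LiOH, 30 % H2O2, THF/H2O (3:1), 0 °C; Na2SO3; 1 M HCl to pH 4, 0 °C
Reagents that add atoms: hydrogen peroxide (as LiOOH), OO
Why: hydroperoxide cleavage of the Evans imide at the exocyclic carbonyl, followed by sulfite reduction of the peracid, should release the acid without epimerising C3.

Step 10
Reactants: 15 prop-2-yn-1-ol
Product: 17 (2E)-3-iodo-2-methylprop-2-en-1-ol, via E-alkenylalane 16 (not isolated)
Conditions: AlMe3 (3 equiv), Cp2ZrCl2 (0.25 equiv), CH2Cl2, 0 °C → rt; I2, THF, −30 → 0 °C; aq. K2CO3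
Reagents that add atoms: trimethylaluminium, C[Al](C)C; iodine, II
Why: Negishi zirconium-catalysed carboalumination adds methyl and aluminium syn across the alkyne with aluminium at the terminus, and iodinolysis with retention gives the (E)-iodide.

Step 11
Reactants: 17 (2E)-3-iodo-2-methylprop-2-en-1-ol
Product: 18 (2E)-3-iodo-2-methylprop-2-enal
Conditions: MnO2, CH2Cl2, rt
Reagents that add atoms: none
Why: manganese dioxide oxidation of the allylic alcohol to the enal without olefin isomerisation.

Step 12
Reactants: 18 (2E)-3-iodo-2-methylprop-2-enal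
Product: 19 (1E,3S)-1-iodo-2-methylpent-1-en-3-ol
Conditions: Et2Zn (2 equiv), (−)-3-exo-morpholinoisoborneol (4 mol %), toluene/hexane, 0 °C; aq. NH4Cl
Reagents that add atoms: diethylzinc, CC[Zn]CC
Why: amino-alcohol-catalysed enantioselective addition of diethylzinc to an α-branched enal; the ligand antipode that gives (S)-1-phenylpropan-1-ol from benzaldehyde should give the (S)-carbinol (C14), the alkenyl group taking the place of phenyl.

Step 13
Reactants: 14 acid (named in step 9); 19 (1E,3S)-1-iodo-2-methylpent-1-en-3-ol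
Product: 21 (1E,3S)-1-iodo-2-methylpent-1-en-3-yl (2R,3R)-3-[(4R)-2,2-dimethyl-4-(prop-2-yn-1-yl)-1,3-dioxolan-4-yl]-2-methyl-3-[(triethylsilyl)oxy]propanoate, via mixed anhydride 20 (not isolated)
Conditions: 2,4,6-trichlorobenzoyl chloride, Et3N, THF, rt; then 19, DMAP, toluene, rt
Reagents that add atoms: none
Why: Yamaguchi esterification through the mixed anhydride and the acylpyridinium ion; acylation at oxygen retains the C14 configuration.

Step 14
Reactants: 21 iodo ester (named in step 13); 22 (2E)-but-2-enal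
Product: 24 (2E,5E,7S)-4-hydroxy-6-methylnona-2,5-dien-7-yl ester of acid 14 (both C4 epimers of the dienyl chain), via alkenylchromium dichloride 23 (not isolated)
Conditions: CrCl2 (5 equiv), NiCl2 (2 mol %), DMSO/THF, rt
Reagents that add atoms: none
Why: Nozaki–Hiyama–Kishi coupling; zerovalent nickel inserts into the C–I bond, transmetalation gives the alkenylchromium with retained E geometry, and this adds 1,2 to the enal while tolerating ester, silyl ether, acetonide and alkyne (the new carbinol is oxidised in the next step).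

Step 15
Reactants: 24 dienol ester (named in step 14)
Product: 25 (2E,5E,7S)-6-methyl-4-oxonona-2,5-dien-7-yl (2R,3R)-3-[(4R)-2,2-dimethyl-4-(prop-2-yn-1-yl)-1,3-dioxolan-4-yl]-2-methyl-3-[(triethylsilyl)oxy]propanoate
Conditions: DMP, NaHCO3, CH2Cl2, 0 °C
Reagents that add atoms: none
Why: buffered Dess–Martin oxidation of the doubly allylic alcohol gives the cross-conjugated dienone and converges both carbinol epimers.

Step 16
Reactants: 25 ynenone ester (named in step 15)
Product: 27 (3R,4R,5R,7E,9S,12E,14S)-14-ethyl-5-hydroxy-5-(hydroxymethyl)-3,7,9,13-tetramethyl-4-[(triethylsilyl)oxy]-1-oxacyclotetradeca-7,12-diene-2,11-dione 5-O,5'-O-isopropylidene acetal, via methylzinc enolate 26 (not isolated)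
Conditions: Ni(cod)2 (20 mol %), BINOL-derived N,N-bis(1-phenylethyl)phosphoramidite (40 mol %; the unlike axis/amine diastereomer, of the enantiomeric series that gives (9S)-27), Me2Zn (3 equiv), THF, 0 °C → rt, 25 added by syringe pump (final 0.002 M); aq. NH4Cl
Reagents that add atoms: dimethylzinc, C[Zn]C
Why: Proposed new method: zerovalent nickel binds the terminal alkyne (C7≡C8) and the (E)-crotyl C9=C10 of the cross-conjugated dienone and couples them oxidatively to a nickelacycle (alkenylnickel/O-bound nickel enolate) containing the new C8–C9 bond, Me2Zn then transfers methyl to nickel and zinc to the enolate oxygen, and C7–CH3 reductive elimination returns zerovalent nickel and leaves zinc enolate 26, which is protonated at C10 on work-up. The closest known reaction types are the nickel-catalysed three-component coupling of enones, terminal alkynes and dialkylzincs (intermolecular and for five-membered rings) and the nickel-catalysed reductive macrocyclisation of ynals; an alkylative enone–alkyne macrocyclisation has not been shown. The 14-membered ring closes in the endo mode at both π-systems (14-endo-dig at the alkyne, endo at the enone), since the unsubstituted alkyne terminus C8 joins the enone β-carbon C9, the regiochemistry that terminal alkynes show with small monodentate ligands. Syn addition of C9 and CH3 across the alkyne fixes the 7E olefin, and the new stereocentre C9 (S) is set in the oxidative cyclisation by the enone π-face that the chiral phosphoramidite–nickel fragment selects on the fixed (E)-crotyl geometry, the resident centres C5 and C14 lying four and five bonds away and expected to bias it only weakly. The step needs chemoselectivity for the crotyl arm, which the inertness of the β,β-disubstituted C12=C13 arm toward oxidative cyclisation should secure, and preference for ring closure over oligomerisation and over direct nickel-catalysed 1,4-transfer of methyl, which slow addition at high dilution should secure.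

Step 17
Reactants: 27 macrocyclic C11 ketone (named in step 16)
Product: 28 (3R,4R,5R,7E,9S,12E,14S)-14-ethyl-5-hydroxy-5-(hydroxymethyl)-3,7,9,13-tetramethyl-11-methylidene-4-[(triethylsilyl)oxy]-1-oxacyclotetradeca-7,12-dien-2-one 5-O,5'-O-isopropylidene acetal
Conditions: Zn, CH2Br2, TiCl4, THF, 0–5 °C (reagent pre-formed); 27 in CH2Cl2, 0 °C → rt
Reagents that add atoms: dibromomethane, BrCBr
Why: Takai–Lombardo methylenation; the non-basic zinc/titanium methylene reagent should convert the C11 ketone into the 1,1-disubstituted olefin in preference to the lactone and without enolisation at C10 or C3.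

Step 18
Reactants: 28 methylidene macrolactone silyl ether (named in step 17)
Product: 29 (3R,4R,5R,7E,9S,12E,14S)-14-ethyl-4,5-dihydroxy-5-(hydroxymethyl)-3,7,9,13-tetramethyl-11-methylidene-1-oxacyclotetradeca-7,12-dien-2-one 5-O,5'-O-isopropylidene acetal
Conditions: HF·pyridine, pyridine, THF, 0 °C → rt
Reagents that add atoms: none
Why: fluoride-mediated cleavage of the triethylsilyl ether under pyridine-buffered conditions that should leave the acetonide and the dienes untouched.

Step 19
Reactants: 29 C4 alcohol (named in step 18)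
Product: 30 (3R,5R,7E,9S,12E,14S)-14-ethyl-5-hydroxy-5-(hydroxymethyl)-3,7,9,13-tetramethyl-11-methylidene-1-oxacyclotetradeca-7,12-diene-2,4-dione 5-O,5'-O-isopropylidene acetal
Conditions: DMP, NaHCO3, CH2Cl2, 0 °C → rt
Reagents that add atoms: none
Why: buffered Dess–Martin oxidation of the C4 alcohol to the β-keto lactone under near-neutral conditions chosen to keep the C3 methyl centre from epimerising.

Step 20
Reactants: 30 β-keto lactone acetonide (named in step 19)
Product: 31 (3R,5R,7E,9S,12E,14S)-14-ethyl-5-hydroxy-5-(hydroxymethyl)-3,7,9,13-tetramethyl-11-methylidene-1-oxacyclotetradeca-7,12-diene-2,4-dione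
Conditions: AcOH/THF/H2O (3:1:1), 35 °C
Reagents that add atoms: none
Why: mild acid hydrolysis of the terminal acetonide releases the tertiary and primary hydroxyls; no C–O bond at C5 is broken, so its configuration is retained.

**Compound list**

1 | 2-methylidenepropane-1,3-diol | C=C(CO)CO | starting material
2 | 2-{[(4-methoxyphenyl)methoxy]methyl}prop-2-en-1-ol | C=C(CO)COCc1ccc(OC)cc1 | intermediate
3 | [(2S)-2-{[(4-methoxyphenyl)methoxy]methyl}oxiran-2-yl]methanol | OC[C@@]1(COCc2ccc(OC)cc2)CO1 | intermediate
4 | (2R)-2-{[(4-methoxyphenyl)methoxy]methyl}pent-4-yne-1,2-diol | OC[C@@](O)(COCc1ccc(OC)cc1)CC#C | intermediate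
5 | (4S)-4-{[(4-methoxyphenyl)methoxy]methyl}-2,2-dimethyl-4-(prop-2-yn-1-yl)-1,3-dioxolane | COc1ccc(COC[C@]2(COC(C)(C)O2)CC#C)cc1 | intermediate
6 | [(4S)-2,2-dimethyl-4-(prop-2-yn-1-yl)-1,3-dioxolan-4-yl]methanol | OC[C@]1(COC(C)(C)O1)CC#C | intermediate
7 | (4R)-2,2-dimethyl-4-(prop-2-yn-1-yl)-1,3-dioxolane-4-carbaldehyde | O=C[C@]1(COC(C)(C)O1)CC#C | intermediate
8 | (4R)-4-benzyl-3-propanoyl-1,3-oxazolidin-2-one | CCC(=O)N1[C@H](Cc2ccccc2)COC1=O | starting material
9 | dibutylboron Z-enolate of 8 (not isolated) | C/C=C(\OB(CCCC)CCCC)N1[C@H](Cc2ccccc2)COC1=O | intermediate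
10 | dibutylboron aldolate of 11 (not isolated) | O=C1OC[C@@H](Cc2ccccc2)N1C(=O)[C@H](C)[C@@H](OB(CCCC)CCCC)[C@]3(COC(C)(C)O3)CC#C | intermediate
11 | (4R)-4-benzyl-3-{(2R,3R)-3-[(4R)-2,2-dimethyl-4-(prop-2-yn-1-yl)-1,3-dioxolan-4-yl]-3-hydroxy-2-methylpropanoyl}-1,3-oxazolidin-2-one | O=C1OC[C@@H](Cc2ccccc2)N1C(=O)[C@H](C)[C@@H](O)[C@]3(COC(C)(C)O3)CC#C | intermediate
12 | triethylsilyl ether of 11 | O=C1OC[C@@H](Cc2ccccc2)N1C(=O)[C@H](C)[C@@H](O[Si](CC)(CC)CC)[C@]3(COC(C)(C)O3)CC#C | intermediate
13 | peroxy acid corresponding to 14 (not isolated) | OOC(=O)[C@H](C)[C@@H](O[Si](CC)(CC)CC)[C@]1(COC(C)(C)O1)CC#C | intermediate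
14 | (2R,3R)-3-[(4R)-2,2-dimethyl-4-(prop-2-yn-1-yl)-1,3-dioxolan-4-yl]-2-methyl-3-[(triethylsilyl)oxy]propanoic acid | OC(=O)[C@H](C)[C@@H](O[Si](CC)(CC)CC)[C@]1(COC(C)(C)O1)CC#C | intermediate
15 | prop-2-yn-1-ol | C#CCO | starting material
16 | (E)-alkenyldimethylalane, O-dimethylaluminium alkoxide (not isolated) | C[Al](C)/C=C(\C)CO[Al](C)C | intermediate
17 | (2E)-3-iodo-2-methylprop-2-en-1-ol | OC/C(C)=C/I | intermediate
18 | (2E)-3-iodo-2-methylprop-2-enal | O=C/C(C)=C/I | intermediate
19 | (1E,3S)-1-iodo-2-methylpent-1-en-3-ol | CC[C@H](O)/C(C)=C/I | intermediate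
20 | mixed 2,4,6-trichlorobenzoic anhydride of 14 (not isolated) | O=C(OC(=O)c1c(Cl)cc(Cl)cc1Cl)[C@H](C)[C@@H](O[Si](CC)(CC)CC)[C@]2(COC(C)(C)O2)CC#C | intermediate
21 | (1E,3S)-1-iodo-2-methylpent-1-en-3-yl ester of 14 | I/C=C(\C)[C@H](CC)OC(=O)[C@H](C)[C@@H](O[Si](CC)(CC)CC)[C@]1(COC(C)(C)O1)CC#C | intermediate
22 | (2E)-but-2-enal | C/C=C/C=O | starting material
23 | alkenylchromium dichloride from 21 (not isolated) | Cl[Cr](Cl)/C=C(\C)[C@H](CC)OC(=O)[C@H](C)[C@@H](O[Si](CC)(CC)CC)[C@]1(COC(C)(C)O1)CC#C | intermediate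
24 | (2E,5E,7S)-4-hydroxy-6-methylnona-2,5-dien-7-yl ester of 14 (C4 epimers of the dienyl chain) | C/C=C/C(O)/C=C(\C)[C@H](CC)OC(=O)[C@H](C)[C@@H](O[Si](CC)(CC)CC)[C@]1(COC(C)(C)O1)CC#C | intermediate
25 | (2E,5E,7S)-6-methyl-4-oxonona-2,5-dien-7-yl ester of 14 (ynenone) | C/C=C/C(=O)/C=C(\C)[C@H](CC)OC(=O)[C@H](C)[C@@H](O[Si](CC)(CC)CC)[C@]1(COC(C)(C)O1)CC#C | intermediate
26 | macrocyclic methylzinc enolate (C10=C11–OZnMe; not isolated) | C[Zn]OC=1/C=C(\C)[C@H](CC)OC(=O)[C@H](C)[C@@H](O[Si](CC)(CC)CC)[C@]2(COC(C)(C)O2)C/C(C)=C/[C@@H](C)C1 | intermediate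
27 | (3R,4R,5R,7E,9S,12E,14S)-14-ethyl-3,7,9,13-tetramethyl-4-[(triethylsilyl)oxy]-1-oxacyclotetradeca-7,12-diene-2,11-dione with the C5 OH and C5 CH2OH as acetonide | O=C1/C=C(\C)[C@H](CC)OC(=O)[C@H](C)[C@@H](O[Si](CC)(CC)CC)[C@]2(COC(C)(C)O2)C/C(C)=C/[C@@H](C)C1 | intermediate
28 | C11-methylidene analogue of 27 | C=C1/C=C(\C)[C@H](CC)OC(=O)[C@H](C)[C@@H](O[Si](CC)(CC)CC)[C@]2(COC(C)(C)O2)C/C(C)=C/[C@@H](C)C1 | intermediate
29 | C4 alcohol (desilylated 28) | C=C1/C=C(\C)[C@H](CC)OC(=O)[C@H](C)[C@@H](O)[C@]2(COC(C)(C)O2)C/C(C)=C/[C@@H](C)C1 | intermediate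
30 | C4 ketone, acetonide of the target | C=C1/C=C(\C)[C@H](CC)OC(=O)[C@H](C)C(=O)[C@]2(COC(C)(C)O2)C/C(C)=C/[C@@H](C)C1 | intermediate
31 | (3R,5R,7E,9S,12E,14S)-14-ethyl-5-hydroxy-5-(hydroxymethyl)-3,7,9,13-tetramethyl-11-methylidene-1-oxacyclotetradeca-7,12-diene-2,4-dione | C=C1/C=C(\C)[C@H](CC)OC(=O)[C@H](C)C(=O)[C@](O)(CO)C/C(C)=C/[C@@H](C)C1 | target

**Step count and risks**

Total steps: 20. Longest linear sequence: 17 (steps 1–9 and 13–20); steps 10–12 form the second branch.

Steps most likely to fail:

Step 16 (key step). What may go wrong: ring closure may lose to intermolecular coupling and oligomerisation; nickel may transfer methyl directly to the enone in a 1,4-sense; the alkyne may insert in the exo mode; and π-facial discrimination at C9 by the catalyst may be insufficient. The fallback makes the C8–C9 bond between two fragments by known chemistry and closes the ring at the lactone. It sets out from acid 14 and iodo alcohol 19 and returns at macrocyclic ketone 27. Acid 14 would be esterified with Me3SiCHN2 (MeOH/toluene) to the methyl ester F1. Copper-catalysed syn methylboration of its terminal alkyne (CuCl, Xantphos, B2pin2, MeI, NaOtBu, THF) would place boron on the terminal carbon and methyl on the internal one, giving the (E)-alkenyl pinacolboronate F2. Alcohol 19 would be deprotonated (MeLi), subjected to iodine–lithium exchange (t-BuLi, −78 °C) and acylated with (E)-N-methoxy-N-methylbut-2-enamide to give the hydroxy dienone F3. A Hayashi–Miyaura 1,4-addition of F2 to the crotyl arm of F3 ([Rh(OH)(cod)]2, (R)-BINAP, aq. K3PO4, dioxane, 40 °C) should give the seco hydroxy ester F4, with C9 set by the ligand (antipode chosen for S). Hydrolysis with Me3SnOH (1,2-dichloroethane, 70 °C) would give the seco acid F5, and Yamaguchi macrolactonisation at high dilution would give 27.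

Step 17. What may go wrong: methylenation of the conjugated, hindered C11 ketone may stall, or the Lewis-acidic titanium reagent may strip the silyl ether or the acetonide. The fallback is a Peterson olefination. It sets out from ketone 27 and returns at alcohol 29. Addition of Me3SiCH2Li/CeCl3 (THF, −78 °C), selective for the ketone over the lactone, would give the β-hydroxysilane F6. Treatment with HF·pyridine in THF should then bring about the Peterson elimination to the exocyclic methylidene and the removal of the triethylsilyl group in one operation, giving 29 directly.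

Step 20. What may go wrong: under the acid needed to hydrolyse the acetonide, the β-keto lactone may epimerise at C3, the α-hydroxy ketone may undergo an acyloin shift, or the diene may isomerise. The fallback changes the order of the endgame so that the acetonide is removed before the ketone exists. It sets out from alcohol 29 and returns at target 31. Hydrolysis of the acetonide at the more robust β-hydroxy lactone stage (AcOH/THF/H2O) would give the triol F7. Selective silylation of the primary hydroxyl (TESCl, imidazole, CH2Cl2, −40 °C) would give the primary silyl ether F8. Dess–Martin oxidation of the C4 secondary alcohol (the tertiary alcohol is inert) would give the keto silyl ether F9, and pyridine-buffered HF·pyridine would give 31.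

Further compounds
F1 | step 16 | methyl ester of acid 14 | COC(=O)[C@H](C)[C@@H](O[Si](CC)(CC)CC)[C@]1(COC(C)(C)O1)CC#C
F2 | step 16 | (E)-alkenyl pinacolboronate from F1 (methyl on C7, boron on C8) | COC(=O)[C@H](C)[C@@H](O[Si](CC)(CC)CC)[C@]1(COC(C)(C)O1)C/C(C)=C/B2OC(C)(C)C(C)(C)O2
F3 | step 16 | (2E,5E,7S)-7-hydroxy-6-methylnona-2,5-dien-4-one | C/C=C/C(=O)/C=C(\C)[C@H](CC)O
F4 | step 16 | seco hydroxy ester (methyl ester; C9 S; C11 ketone; C14 OH free) | COC(=O)[C@H](C)[C@@H](O[Si](CC)(CC)CC)[C@]1(COC(C)(C)O1)C/C(C)=C/[C@@H](C)CC(=O)/C=C(\C)[C@H](CC)O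
F5 | step 16 | seco acid corresponding to F4 | OC(=O)[C@H](C)[C@@H](O[Si](CC)(CC)CC)[C@]1(COC(C)(C)O1)C/C(C)=C/[C@@H](C)CC(=O)/C=C(\C)[C@H](CC)O
F6 | step 17 | β-hydroxysilane (C11 tertiary alcohol bearing CH2SiMe3; C11 epimers) | C[Si](C)(C)CC1(O)/C=C(\C)[C@H](CC)OC(=O)[C@H](C)[C@@H](O[Si](CC)(CC)CC)[C@]2(COC(C)(C)O2)C/C(C)=C/[C@@H](C)C1
F7 | step 20 | triol (C4 OH, C5 OH, C5 CH2OH free) | C=C1/C=C(\C)[C@H](CC)OC(=O)[C@H](C)[C@@H](O)[C@](O)(CO)C/C(C)=C/[C@@H](C)C1
F8 | step 20 | primary triethylsilyl ether of F7 | C=C1/C=C(\C)[C@H](CC)OC(=O)[C@H](C)[C@@H](O)[C@](O)(CO[Si](CC)(CC)CC)C/C(C)=C/[C@@H](C)C1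
F9 | step 20 | C4 ketone, primary triethylsilyl ether of the target | C=C1/C=C(\C)[C@H](CC)OC(=O)[C@H](C)C(=O)[C@](O)(CO[Si](CC)(CC)CC)C/C(C)=C/[C@@H](C)C1
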